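We start with a count: each target made takes one first nucleophile, and each other capture product takes one second nucleophile. The flask asked about charges 12 mM of substrate, 12.0 mM of the first and 14.4 mM of the second.

| flask | substrate | first nucleophile | second nucleophile | remark | time |
|---|---|---|---|---|---|
| west | 6 mM | 12 mM | 14.4 mM | run made earlier |  |
| south-west | 24 mM | 12 mM | 14.4 mM | run made earlier |  |
| north-east | 12 mM | 12 mM | 29 mM | run made earlier |  |
| flask | 12 mM | 12.0 mM | 14.4 mM |  | 20 h |

| run | time / h | target / % | other capture product / % | substrate / % |
|---|---|---|---|---|
| west | 2.50 | 43.6 | 12.0 | 0 |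
| west | 8.00 | 43.6 | 13.6 | 0 |
| west | 12.0 | 43.0 | 12.1 | 1.3 |
| west | 20.0 | 42.9 | 11.6 | 0.4 |
| south-west | 2.50 | 35.5 | 11.3 | 0 |
| south-west | 8.00 | 36.3 | 15.2 | 1.2 |
| south-west | 12.0 | 33.6 | 15.4 | 0 |
| south-west | 20.0 | 36.0 | 13.6 | 0 |
| north-east | 5.00 | 39.6 | 19.6 | 0 |
| north-east | 10.0 | 37.0 | 17.0 | 0.6 |
| north-east | 15.0 | 37.1 | 19.7 | 0 |
| north-east | 20.0 | 37.0 | 22.1 | 2.1 |

(readings scatter by 1 percentage point)

- ratio of target to other capture product at 1.0 min
- ratio of target to other capture product at 30 min
- ratio of target to other capture product at 20 h

- the earlier runs were read with a standard deviation of 1 percentage point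
- reactions considered so far: substrate -> intermediate; first nucleophile + intermediate -> target; second nucleophile + intermediate -> other capture product; intermediate -> solvolysis product; 2 second nucleophile -> self-condensation product; first nucleophile -> decomposed reagent

The west and south-west runs look contradictory. Their nucleophile charges are equal, yet averaged over the readings west shows target 43.3% and other capture product 12.3%, a ratio of 3.52, while south-west shows 35.4% and 13.9%, a ratio of 2.55. But capture in south-west takes 8.48 mM of the first nucleophile against 2.60 mM in west, so [first nucleophile] falls further there. Each capture rate is proportional to its nucleophile, so if capture is the main drain, the integrated falls keep a constant quotient. For each nucleophile we take the logarithm of its charge over its charge less what capture took, and divide the first logarithm by the second. West gives 4.62 and south-west 4.67. We call this quotient S, the capture-only log quotient. It is a number read from the runs, and it stands for the selectivity factor only on the assumption that capture is the main drain of both nucleophiles. On that assumption we reckon for the flask's start S times [first nucleophile]/[second nucleophile], which is 3.85.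

The forecast, a little lower, says 3.7, then 3.5, then 3.1, as “the cumulative ratio drifts down”.

The flask gives 3.14, 3.23 and 3.23.

    substrate → intermediate (k = 0.0130 s⁻¹)
    first nucleophile + intermediate → target (k = 7.31 M⁻¹ s⁻¹)
    second nucleophile + intermediate → other capture product (k = 1.96 M⁻¹ s⁻¹)
    intermediate → solvolysis product (k = 0.0745 s⁻¹)
    2 second nucleophile → self-condensation product (k = 0.137 M⁻¹ s⁻¹)
    first nucleophile → decomposed reagent (k = 2.13 × 10⁻⁴ s⁻¹)

The forecast's early value is too high by a factor of 1.18; its other two stand within tolerance. The flask's end amounts give S = 4.72, yet its early ratio over the charge ratio is 3.77. The assumption does not hold in this flask: by 20.0 h self-condensation has taken 12.8 mM of the second nucleophile against 1.53 mM taken by capture, and S stands above the ratio of the two capture constants, 3.73. The neighbour flask with 30 mM of first nucleophile ends with target 65.9% and other capture product 7.58%, so S = 4.69, and S times its charge ratio is 9.77. That neighbour flask shows a ratio of 8.10 at 1.0 min and 8.69 at 20 h.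

All runs are calculated on assumed constants; the scatter is artificial.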